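**Plan**

- Retrosynthesis (isochromene numbering of the target): cut O2–C1 of the pyran (addition–elimination of the C3 hydroxyl on a methoxymethylene), then C4a–C8a of the carbocycle (intramolecular Heck), then the stearate C–O bond, the C6–C5 bond (alkynyl ketone) and the C7–C8 bond (enolate acylation).
- Enabling feature: the carbocycle C4a–C5–C6–C7–C8–C8a holds a cross-conjugated diene, C4a=C5 inside the ring and C8a=C1 exocyclic to it, joined by the C4a–C8a single bond. A vinyl bromide at C4a and the alkene C8a=C1 give exactly this array on Heck coupling.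
- Forward: lactic acid dioxolanone, C-acylation (C7–C8), alkynyllithium opening of the lactone (C6–C5, chain joined), stearoylation, hydrobromination, Heck closure of the carbocycle, then desilylation and closure of the pyran.
- Stereochemistry: C7 comes from (R)-lactic acid by self-regeneration of stereocentres (acyl group enters trans to tert-butyl, overall retention). C3 comes from (R)-propylene oxide and is never touched. The (Z)-bromoalkene comes from anti hydrobromination of the ynone.

Key step: step 10

Remark on the chemistry: C1–C8a labels are those of the isochromene skeleton and are used for the corresponding carbons of all intermediates. The CIP label of C7 reads S in the open-chain compounds and R after ring closure only because the ranking of its two acyl arms changes; the arrangement in space stays the same. TBS = tert-butyldimethylsilyl.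

**Route**

Step 1
Reactants: 1 (R)-lactic acid; 2 pivalaldehyde (2,2-dimethylpropanal)
Product: 3 (2R,5R)-2-tert-butyl-5-methyl-1,3-dioxolan-4-one (tert-butyl and methyl cis)
Conditions: TsOH·H2O (cat.), H2SO4 (cat.), pentane, reflux, azeotropic removal of water; crystallisation from pentane, −78 °C
Reagents that add atoms: none
Why: Acid-catalysed acetalisation of the α-hydroxy acid is reversible, so the 2,5-cis dioxolanone should prevail under thermodynamic control and be enriched by crystallisation, which sets the acetal carbon as R relative to the lactate centre.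

Step 2
Reactants: 4 methyl (E)-3-methoxyacrylate
Product: 5 (E)-3-methoxyacrylic acid
Conditions: NaOH, H2O/MeOH, rt; then cold 1 M HCl to pH 2, EtOAc extraction
Reagents that add atoms: sodium hydroxide, [Na+].[OH-]
Why: Saponification of the methyl ester by acyl–oxygen cleavage leaves the vinylogous carbonate and its E geometry intact as long as the acidification is cold and brief.

Step 3
Reactants: 5 (E)-3-methoxyacrylic acid
Product: 6 (E)-3-methoxyacryloyl chloride
Conditions: (COCl)2, DMF (cat.), CH2Cl2, 0 °C → rt; evaporation, used at once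
Reagents that add atoms: oxalyl chloride, O=C(Cl)C(=O)Cl
Why: Acid chloride formation through the chloroiminium catalyst generated from DMF runs under mild anhydrous conditions that the enol ether tolerates.

Step 4
Reactants: 3 (2R,5R)-2-tert-butyl-5-methyl-1,3-dioxolan-4-one; 6 (E)-3-methoxyacryloyl chloride
Product: 8 (2R,5S)-2-tert-butyl-5-[(2E)-3-methoxyprop-2-enoyl]-5-methyl-1,3-dioxolan-4-one (methyl cis to tert-butyl), via lithium dioxolanone enolate 7 (not isolated)
Conditions: LiN(SiMe3)2, THF, −78 °C; enolate cannulated into 6, THF, −78 °C; aq. NH4Cl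
Reagents that add atoms: none
Why: Self-regeneration of stereocentres: deprotonation erases C5 but the acetal centre persists, and Claisen-type C-acylation of the lithium enolate by the acid chloride takes place on the face opposite the tert-butyl group, so the acyl group replaces the former hydrogen with retention and sets the quaternary carbon (later C7); the product cannot enolise, so no proton transfer consumes enolate.

Step 5
Reactants: 9 (R)-propylene oxide; 10 lithium acetylide–ethylenediamine complex (LiC≡CH·H2NCH2CH2NH2)
Product: 11 (R)-pent-4-yn-2-ol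
Conditions: DMSO, 5 °C → rt; H2O; distillation
Reagents that add atoms: none
Why: SN2 opening of the epoxide by the acetylide at the unsubstituted carbon leaves the stereocentre untouched, so the R configuration passes into the homopropargylic alcohol.

Step 6
Reactants: 11 (R)-pent-4-yn-2-ol
Product: 12 (R)-tert-butyldimethyl(pent-4-yn-2-yloxy)silane
Conditions: TBSCl, imidazole, CH2Cl2, 0 °C → rt
Reagents that add atoms: tert-butyldimethylsilyl chloride, CC(C)(C)[Si](C)(C)Cl
Why: Imidazole-promoted silylation of a secondary alcohol gives an ether that withstands the organolithium, mild-acid and palladium steps that follow.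

Step 7
Reactants: 8 (2R,5S)-2-tert-butyl-5-[(2E)-3-methoxyprop-2-enoyl]-5-methyl-1,3-dioxolan-4-one; 12 (R)-tert-butyldimethyl(pent-4-yn-2-yloxy)silane
Product: 15 (1E,4S,9R)-9-[(tert-butyldimethylsilyl)oxy]-4-hydroxy-1-methoxy-4-methyldec-1-en-6-yne-3,5-dione, via lithium acetylide 13 (not isolated), via lithium hemiketal alkoxide 14 (not isolated)
Conditions: 12, n-BuLi, THF, −78 °C; added slowly to 8, THF, −78 °C; AcOH, −78 °C → rt; pH 7 buffer
Reagents that add atoms: none
Why: Nucleophilic acyl substitution of a lactone by an alkynyllithium (ynone synthesis): the acylal-type dioxolanone carbonyl is far more electrophilic than the vinylogous-ester ketone, the tetrahedral lithium alkoxide persists at −78 °C and so blocks a second addition, and on protonation it opens and sheds pivalaldehyde to uncover the tertiary alcohol without touching the quaternary centre.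

Step 8
Reactants: 15 (1E,4S,9R)-9-[(tert-butyldimethylsilyl)oxy]-4-hydroxy-1-methoxy-4-methyldec-1-en-6-yne-3,5-dione; 16 stearoyl chloride (octadecanoyl chloride)
Product: 18 (1E,4S,9R)-9-[(tert-butyldimethylsilyl)oxy]-1-methoxy-4-methyl-3,5-dioxodec-1-en-6-yn-4-yl octadecanoate, via lithium tertiary alkoxide 17 (not isolated)
Conditions: LiN(SiMe3)2, THF, −78 °C; then 16, −78 → −30 °C; pH 7 buffer
Reagents that add atoms: none
Why: O-acylation of a preformed lithium alkoxide by an acid chloride at low temperature is the standard esterification of a hindered tertiary alcohol, needs no nucleophilic amine that could add to the ynone, and should be fast enough to outrun acyl shift of the α-ketol.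

Step 9
Reactants: 18 (1E,4S,9R)-9-[(tert-butyldimethylsilyl)oxy]-1-methoxy-4-methyl-3,5-dioxodec-1-en-6-yn-4-yl octadecanoate
Product: 19 (1E,4S,6Z,9R)-7-bromo-9-[(tert-butyldimethylsilyl)oxy]-1-methoxy-4-methyl-3,5-dioxodeca-1,6-dien-4-yl octadecanoate
Conditions: LiBr, AcOH, MeCN, rt
Reagents that add atoms: lithium bromide, [Li+].[Br-]
Why: Hydrohalogenation of an electron-poor alkyne with a halide salt in acetic acid: bromide adds to the β-carbon (C4a) of the ynone and the allenolate is protonated anti, which should give the (Z)-β-bromoenone (bromine cis to the C6 carbonyl) under kinetic control while the less electrophilic β-methoxy enone and the silyl ether stay intact.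

Step 10
Reactants: 19 (1E,4S,6Z,9R)-7-bromo-9-[(tert-butyldimethylsilyl)oxy]-1-methoxy-4-methyl-3,5-dioxodeca-1,6-dien-4-yl octadecanoate
Product: 20 (1R,5Z)-4-[(2R)-2-[(tert-butyldimethylsilyl)oxy]propyl]-5-(methoxymethylidene)-1-methyl-2,6-dioxocyclohex-3-en-1-yl octadecanoate
Conditions: Pd(OAc)2 (10 mol %), P(o-tol)3 (20 mol %), Ag2CO3, degassed MeCN, 70 °C
Reagents that add atoms: none
Why: Zerovalent palladium, formed from Pd(OAc)2 and P(o-tol)3, inserts into the activated C4a–Br bond of the (Z)-bromoenone; the vinylpalladium species, made cationic by silver, adds syn across C8a=C1 with carbon bonding to C8a, and syn β-hydride loss from C8a (its hydrogen is the only β-hydrogen, reached by rotation about the exocyclic C8a–C1 bond) restores the methoxymethylene while Ag2CO3 takes up HBr. The closest known reaction type is the intramolecular Heck cyclisation of a vinyl or aryl halide onto the α-carbon of an unsaturated carbonyl unit or onto an enol ether, which routinely closes five- and six-membered rings in the exo mode. The carbocycle C4a–C5–C6–C7–C8–C8a closes 6-exo-trig. No stereocentre is created, the quaternary C7 and the remote C3 cannot epimerise, and syn insertion followed by syn elimination should place the methoxy group cis to the C8 carbonyl (Z), a geometry without consequence for the last step. The selectivity required is bond formation at C8a (6-exo) and not at C1 (7-endo), which the electronic bias of the push–pull alkene would favour; it is secured by the short three-atom tether, by the kinetic preference for the six-membered exo transition state and by the (Z) geometry of the bromoenone, which alone holds palladium on the side of the chain. A weakly nucleophilic phosphine and an inorganic base are chosen so that neither adds to the bromoenone.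

Step 11
Reactants: 20 (1R,5Z)-4-[(2R)-2-[(tert-butyldimethylsilyl)oxy]propyl]-5-(methoxymethylidene)-1-methyl-2,6-dioxocyclohex-3-en-1-yl octadecanoate
Product: 22 (3R,7R)-3,7-dimethyl-6,8-dioxo-3,4,7,8-tetrahydro-6H-isochromen-7-yl octadecanoate, via desilylated hydroxy enol ether 21 (not isolated)
Conditions: HF·pyridine, THF, 0 °C → rt; then PPTS (cat.), PhMe, 50 °C
Reagents that add atoms: none
Why: Fluoride-driven cleavage of the silyl ether frees the C3 hydroxyl, which adds to C1 of the methoxymethylene and expels methanol (oxa-Michael addition–elimination, a vinylogous transesterification that closes the six-membered pyran) under mild acid catalysis that leaves the tertiary ester and both stereocentres untouched.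

**Compound list**

1 | (R)-lactic acid | C[C@@H](O)C(=O)O | starting material
2 | pivalaldehyde | CC(C)(C)C=O | starting material
3 | (2R,5R)-2-tert-butyl-5-methyl-1,3-dioxolan-4-one | C[C@H]1O[C@@H](C(C)(C)C)OC1=O | intermediate
4 | methyl (E)-3-methoxyacrylate | CO/C=C/C(=O)OC | starting material
5 | (E)-3-methoxyacrylic acid | CO/C=C/C(=O)O | intermediate
6 | (E)-3-methoxyacryloyl chloride | CO/C=C/C(=O)Cl | intermediate
7 | lithium (2R)-2-tert-butyl-5-methyl-1,3-dioxol-4-olate (enolate of 3) | CC1=C([O-])O[C@H](C(C)(C)C)O1.[Li+] | intermediate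
8 | (2R,5S)-2-tert-butyl-5-[(2E)-3-methoxyprop-2-enoyl]-5-methyl-1,3-dioxolan-4-one | C[C@@]1(C(=O)/C=C/OC)O[C@@H](C(C)(C)C)OC1=O | intermediate
9 | (R)-propylene oxide | C[C@@H]1CO1 | starting material
10 | lithium acetylide–ethylenediamine complex | [Li+].[C-]#C.NCCN | starting material
11 | (R)-pent-4-yn-2-ol | C#CC[C@@H](C)O | intermediate
12 | (R)-tert-butyldimethyl(pent-4-yn-2-yloxy)silane | C#CC[C@@H](C)O[Si](C)(C)C(C)(C)C | intermediate
13 | lithium (4R)-4-[(tert-butyldimethylsilyl)oxy]pent-1-yn-1-ide | [Li+].[C-]#CC[C@@H](C)O[Si](C)(C)C(C)(C)C | intermediate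
14 | lithium (2R)-2-tert-butyl-4-[(4R)-4-[(tert-butyldimethylsilyl)oxy]pent-1-yn-1-yl]-5-[(2E)-3-methoxyprop-2-enoyl]-5-methyl-1,3-dioxolan-4-olate (C5 as in 8, C4 undefined) | C[C@@]1(C(=O)/C=C/OC)O[C@@H](C(C)(C)C)OC1([O-])C#CC[C@@H](C)O[Si](C)(C)C(C)(C)C.[Li+] | intermediate
15 | (1E,4S,9R)-9-[(tert-butyldimethylsilyl)oxy]-4-hydroxy-1-methoxy-4-methyldec-1-en-6-yne-3,5-dione | C[C@](O)(C(=O)/C=C/OC)C(=O)C#CC[C@@H](C)O[Si](C)(C)C(C)(C)C | intermediate
16 | stearoyl chloride | CCCCCCCCCCCCCCCCCC(=O)Cl | starting material
17 | lithium alkoxide of 15 | C[C@]([O-])(C(=O)/C=C/OC)C(=O)C#CC[C@@H](C)O[Si](C)(C)C(C)(C)C.[Li+] | intermediate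
18 | (1E,4S,9R)-9-[(tert-butyldimethylsilyl)oxy]-1-methoxy-4-methyl-3,5-dioxodec-1-en-6-yn-4-yl octadecanoate | CCCCCCCCCCCCCCCCCC(=O)O[C@](C)(C(=O)C#CC[C@@H](C)O[Si](C)(C)C(C)(C)C)C(=O)/C=C/OC | intermediate
19 | (1E,4S,6Z,9R)-7-bromo-9-[(tert-butyldimethylsilyl)oxy]-1-methoxy-4-methyl-3,5-dioxodeca-1,6-dien-4-yl octadecanoate | CCCCCCCCCCCCCCCCCC(=O)O[C@](C)(C(=O)/C=C(Br)/C[C@@H](C)O[Si](C)(C)C(C)(C)C)C(=O)/C=C/OC | intermediate
20 | (1R,5Z)-4-[(2R)-2-[(tert-butyldimethylsilyl)oxy]propyl]-5-(methoxymethylidene)-1-methyl-2,6-dioxocyclohex-3-en-1-yl octadecanoate | CCCCCCCCCCCCCCCCCC(=O)O[C@]1(C)C(=O)C=C(C[C@@H](C)O[Si](C)(C)C(C)(C)C)/C(=C/OC)C1=O | intermediate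
21 | (1R,5Z)-4-[(2R)-2-hydroxypropyl]-5-(methoxymethylidene)-1-methyl-2,6-dioxocyclohex-3-en-1-yl octadecanoate | CCCCCCCCCCCCCCCCCC(=O)O[C@]1(C)C(=O)C=C(C[C@@H](C)O)/C(=C/OC)C1=O | intermediate
22 | (3R,7R)-3,7-dimethyl-6,8-dioxo-3,4,7,8-tetrahydro-6H-isochromen-7-yl octadecanoate (C1=C8a and C4a=C5 double bonds) | CCCCCCCCCCCCCCCCCC(=O)O[C@]1(C)C(=O)C=C2C[C@@H](C)OC=C2C1=O | target

**Step count and risks**

Total: 11 steps. Longest linear sequence: 8 steps (steps 2, 3, 4, 7, 8, 9, 10, 11, from methyl (E)-3-methoxyacrylate).

Steps most likely to fail: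

1. Step 7. The alkynyllithium may attack the ketone of the vinylogous ester or C1 (conjugate addition–elimination) in place of the lactone carbonyl, or add a second time once the tetrahedral adduct collapses. The fallback sets out from 3 and returns at 15. Enolate 7 is made as in step 4 and treated at −78 °C with (E)-3-methoxyacrolein, giving the lithium aldolate F1, in which C8 is an alkoxide and not a ketone. Lithium acetylide 13 is added to the same flask and can then attack only the lactone carbonyl, giving the dilithium hemiketal adduct F2. Buffered work-up releases pivalaldehyde and gives the diol ynone F3 as a mixture of C8 carbinol epimers. MnO2 in CH2Cl2 should oxidise the allylic secondary alcohol alone and deliver 15.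

2. Step 10. Insertion may occur at C1 (7-endo closure), or insertion into the push–pull alkene may be slow enough that protodebromination, isomerisation of the vinylpalladium species or addition of the ligand to the bromoenone takes over. The fallback sets out from 19 and returns at 22. N-Iodosuccinimide in CH2Cl2/AcOH, followed by NaOAc-mediated loss of acetic acid (iodo-acetoxylation and elimination at the vinylogous ester), should iodinate C8a and give the iodo bromide F4. Me3SnSnMe3 and Pd(PPh3)4 in 1,4-dioxane at 90 °C should stannylate the more reactive C–I bond to the vinylstannane F5 (not isolated), which couples with the C4a–Br bond (Stille–Kelly ring closure). The positions of the two halides then fix where the C4a–C8a bond forms. The product is expected as the E isomer F6 of 20. Under the conditions of step 11 it should give the hydroxy enol ether F7 (not isolated) and then 22.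

3. Step 8. The lithium alkoxide of the 2-hydroxy-1,3-diketone may undergo 1,2-acyl shift or retro-Claisen cleavage before it is acylated, or acylation of the hindered oxygen may stall. The fallback sets out from 15 and returns at 22. Et3SiOTf and 2,6-lutidine (CH2Cl2, −78 °C) silylate the tertiary hydroxyl without forming an alkoxide and give the bis-silyl ether F8. The conditions of steps 9 and 10 applied to it should give the bromoenone F9 and the cyclised triethylsilyl ether F10. HF·pyridine followed by PPTS removes both silyl groups to the diol F11 (not isolated) and closes the pyran to the bicyclic tertiary alcohol F12. Stearoyl chloride 16 with Et3N and DMAP (cat.) in CH2Cl2 then esterifies the tertiary hydroxyl of the rigid bicyclic α-ketol, a well-precedented acylation for cores of this kind, and gives 22.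

**Further compounds**

F1 | step 7 | lithium aldolate from 7 and (E)-3-methoxyacrolein (carbinol epimers) | C[C@@]1(C([O-])/C=C/OC)O[C@@H](C(C)(C)C)OC1=O.[Li+]
F2 | step 7 | dilithium hemiketal adduct of 13 to the lactone carbonyl of F1 | C[C@@]1(C([O-])/C=C/OC)O[C@@H](C(C)(C)C)OC1([O-])C#CC[C@@H](C)O[Si](C)(C)C(C)(C)C.[Li+].[Li+]
F3 | step 7 | (1E,3RS,4S,9R)-9-[(tert-butyldimethylsilyl)oxy]-3,4-dihydroxy-1-methoxy-4-methyldec-1-en-6-yn-5-one | CO/C=C/C(O)[C@](C)(O)C(=O)C#CC[C@@H](C)O[Si](C)(C)C(C)(C)C
F4 | step 10 | (1Z,4R,6Z,9R)-7-bromo-9-[(tert-butyldimethylsilyl)oxy]-2-iodo-1-methoxy-4-methyl-3,5-dioxodeca-1,6-dien-4-yl octadecanoate | CCCCCCCCCCCCCCCCCC(=O)O[C@](C)(C(=O)/C=C(Br)/C[C@@H](C)O[Si](C)(C)C(C)(C)C)C(=O)/C(I)=C/OC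
F5 | step 10 | C8a-trimethylstannyl analogue of F4 | CCCCCCCCCCCCCCCCCC(=O)O[C@](C)(C(=O)/C=C(Br)/C[C@@H](C)O[Si](C)(C)C(C)(C)C)C(=O)/C(=C/OC)[Sn](C)(C)C
F6 | step 10 | (1R,5E)-4-[(2R)-2-[(tert-butyldimethylsilyl)oxy]propyl]-5-(methoxymethylidene)-1-methyl-2,6-dioxocyclohex-3-en-1-yl octadecanoate | CCCCCCCCCCCCCCCCCC(=O)O[C@]1(C)C(=O)C=C(C[C@@H](C)O[Si](C)(C)C(C)(C)C)/C(=C\OC)C1=O
F7 | step 10 | (1R,5E)-4-[(2R)-2-hydroxypropyl]-5-(methoxymethylidene)-1-methyl-2,6-dioxocyclohex-3-en-1-yl octadecanoate | CCCCCCCCCCCCCCCCCC(=O)O[C@]1(C)C(=O)C=C(C[C@@H](C)O)/C(=C\OC)C1=O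
F8 | step 8 | triethylsilyl ether of 15 at the tertiary hydroxyl | CC[Si](CC)(CC)O[C@](C)(C(=O)C#CC[C@@H](C)O[Si](C)(C)C(C)(C)C)C(=O)/C=C/OC
F9 | step 8 | (Z)-bromoenone from F8 (triethylsilyl analogue of 19) | CC[Si](CC)(CC)O[C@](C)(C(=O)/C=C(Br)/C[C@@H](C)O[Si](C)(C)C(C)(C)C)C(=O)/C=C/OC
F10 | step 8 | cyclised triethylsilyl ether (triethylsilyl analogue of 20) | CC[Si](CC)(CC)O[C@]1(C)C(=O)C=C(C[C@@H](C)O[Si](C)(C)C(C)(C)C)/C(=C/OC)C1=O
F11 | step 8 | (6R)-6-hydroxy-3-[(2R)-2-hydroxypropyl]-2-[(Z)-methoxymethylidene]-6-methylcyclohex-3-ene-1,5-dione... drawn as the doubly desilylated analogue of 20 | O[C@]1(C)C(=O)C=C(C[C@@H](C)O)/C(=C/OC)C1=O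
F12 | step 8 | (3R,7R)-7-hydroxy-3,7-dimethyl-3,4-dihydro-6H-isochromene-6,8(7H)-dione | O[C@]1(C)C(=O)C=C2C[C@@H](C)OC=C2C1=O
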